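The route cuts ring A (the benzoate ring: C1 ester carbon, C2 O-prenyl, C4 methyl, C6 aryloxy) at two adjacent positions, the C6–O diaryl ether bond and the C1–CO2 bond. Because the ester at C1 sits between the C2 prenyloxy group and the C6 ether oxygen, a 3-prenyloxy-5-methylbenzyne spanning C1–C6 can take up the ring B phenoxide at C6 and carbon dioxide at C1 in one operation, without forming a ring. The precursors are an ortho-silyl aryl triflate of orcinol monoprenyl ether and a ring B phenol whose benzylic alcohol is masked as a triisopropylsilyl ether; esterification and desilylation finish the synthesis.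

Key step: step 10

Remark: the target has no stereocentre and no alkene capable of E/Z isomerism, so no configuration has to be set. The phenol partner is converted completely into its potassium phenoxide before the aryne is released, so that no O–H proton is present when the aryl anion forms. Equivalents in the Conditions lines are proposed charges.

Step 1
Reactants: 1 orcinol (5-methylbenzene-1,3-diol); 2 prenyl bromide (1-bromo-3-methylbut-2-ene)
Product: 3 3-methyl-5-(3-methylbut-2-enyloxy)phenol
Conditions: 1 (3 equiv), 2 (1 equiv), K2CO3 (1.2 equiv), acetone, 56 °C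
Reagents that add atoms: prenyl bromide 2, CC(C)=CCBr
Why: Williamson etherification in which the excess of the symmetrical diol should hold the reaction at the mono-ether and the weak carbonate base in acetone favours O- over C-allylation.

Step 2
Reactants: 3 3-methyl-5-(3-methylbut-2-enyloxy)phenol
Product: 4 3-methyl-5-(3-methylbut-2-enyloxy)phenyl N-isopropylcarbamate
Conditions: i-PrNCO, Et3N (cat.), CH2Cl2, 23 °C
Reagents that add atoms: isopropyl isocyanate, CC(C)N=C=O
Why: Amine-catalysed addition of a phenol to an isocyanate (carbamoylation), which installs a strong ortho-directing group that can later be removed under mild base.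

Step 3
Reactants: 4 3-methyl-5-(3-methylbut-2-enyloxy)phenyl N-isopropylcarbamate
Product: 8 5-methyl-3-(3-methylbut-2-enyloxy)-2-(trimethylsilyl)phenyl N-isopropylcarbamate, via N-silyl carbamate 5 (not isolated), via aryllithium 6 (not isolated), via C-silylated N-silyl carbamate 7 (not isolated)
Conditions: TBSOTf, TMEDA, Et2O, 0 to 23 °C; n-BuLi, TMEDA, −78 °C; TMSCl, −78 to 23 °C; aq. NaHSO4
Reagents that add atoms: chlorotrimethylsilane, C[Si](C)(C)Cl
Why: Directed ortho-metalation of the carbamate after transient N-silylation, in which the ring carbon lying between the carbamate oxygen and the prenyloxy oxygen is doubly activated and should be lithiated selectively at −78 °C, quenched by the silyl chloride and freed of the N-silyl group on acidic work-up.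

Step 4
Reactants: 8 5-methyl-3-(3-methylbut-2-enyloxy)-2-(trimethylsilyl)phenyl N-isopropylcarbamate
Product: 10 5-methyl-3-(3-methylbut-2-enyloxy)-2-(trimethylsilyl)phenyl trifluoromethanesulfonate, via silylphenol 9 (not isolated)
Conditions: Et2NH, DBU, MeCN, 40 °C; then PhNTf2, 23 °C
Reagents that add atoms: N-phenylbis(trifluoromethanesulfonimide), O=S(=O)(N(c1ccccc1)S(=O)(=O)C(F)(F)F)C(F)(F)F
Why: E1cB cleavage of the secondary carbamate (the expelled isocyanate is trapped by diethylamine) followed by O-triflation of the resulting phenoxide in the same flask, conditions that leave the aryl–silicon bond and the prenyl ether intact.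

Step 5
Reactants: 11 2-hydroxy-5-methoxybenzaldehyde
Product: 12 3-bromo-2-hydroxy-5-methoxybenzaldehyde
Conditions: Br2, NaOAc, AcOH, 23 °C
Reagents that add atoms: bromine, BrBr
Why: Electrophilic aromatic bromination directed by the phenol, whose para position is blocked by the methoxy group so that the only free ortho position, C3, should be substituted.

Step 6
Reactants: 12 3-bromo-2-hydroxy-5-methoxybenzaldehyde
Product: 13 2,3-dihydroxy-5-methoxybenzaldehyde
Conditions: NaOH (aq.), Cu powder (cat.), 100 °C, N2; then HCl, 0 °C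
Reagents that add atoms: sodium hydroxide, [Na+].[OH-]
Why: Copper-mediated Ullmann-type hydroxylation of an ortho-bromophenoxide, the classical conversion of bromosalicylaldehydes and bromovanillins into catechols, run under nitrogen to protect the electron-rich product.

Step 7
Reactants: 13 2,3-dihydroxy-5-methoxybenzaldehyde; 2 prenyl bromide
Product: 15 2-hydroxy-5-methoxy-3-(3-methylbut-2-enyloxy)benzaldehyde, via disodium catecholate 14 (not isolated)
Conditions: NaH (2.2 equiv), DMSO, 20 °C; then 2 (1.0 equiv), 20 °C; dilute HCl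
Reagents that add atoms: prenyl bromide 2, CC(C)=CCBr
Why: Williamson alkylation of the dianion, in which the 2-oxide is stabilised by conjugation with and chelation to the aldehyde, so the more basic 3-oxide should take up the single equivalent of bromide.

Step 8
Reactants: 15 2-hydroxy-5-methoxy-3-(3-methylbut-2-enyloxy)benzaldehyde
Product: 16 2-(hydroxymethyl)-4-methoxy-6-(3-methylbut-2-enyloxy)phenol
Conditions: NaBH4, MeOH, 0 °C; aq. NH4Cl
Reagents that add atoms: none
Why: Borohydride reduction of the aldehyde to the benzylic alcohol, with a neutral work-up to avoid acid-induced quinone methide formation from the electron-rich salicyl alcohol.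

Step 9
Reactants: 16 2-(hydroxymethyl)-4-methoxy-6-(3-methylbut-2-enyloxy)phenol
Product: 17 4-methoxy-2-(3-methylbut-2-enyloxy)-6-[(triisopropylsilyloxy)methyl]phenol
Conditions: TIPSCl (1.05 equiv), imidazole, CH2Cl2, 0 °C
Reagents that add atoms: chlorotriisopropylsilane, CC(C)[Si](Cl)(C(C)C)C(C)C
Why: Chemoselective silylation of the unhindered primary benzylic hydroxyl, since the phenol is flanked by two ortho substituents and should not accept the bulky silyl group at 0 °C.

Step 10
Reactants: 17 4-methoxy-2-(3-methylbut-2-enyloxy)-6-[(triisopropylsilyloxy)methyl]phenol; 10 5-methyl-3-(3-methylbut-2-enyloxy)-2-(trimethylsilyl)phenyl trifluoromethanesulfonate; 18 carbon dioxide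
Product: 22 2-[4-methoxy-2-(3-methylbut-2-enyloxy)-6-[(triisopropylsilyloxy)methyl]phenoxy]-4-methyl-6-(3-methylbut-2-enyloxy)benzoic acid, via potassium phenoxide 19 (not isolated), via 3-prenyloxy-5-methylbenzyne 20 (not isolated), via aryl anion 21 (not isolated)
Conditions: 17 (1.5 equiv), KH (1.5 equiv), THF, 0 °C; then CO2 (1 atm), KF, 18-crown-6, slow addition of 10 (1.0 equiv), 0 to 23 °C; cold 0.5 M HCl to pH 3
Reagents that add atoms: carbon dioxide 18, O=C=O
Why: Proposed new method: fluoride attacks the trimethylsilyl group of 10 and triflate departs to give aryne 20, whose C1–C6 triple bond is polarised and distorted by the inductively withdrawing C2 prenyloxy group, so that phenoxide 19 should bond through oxygen to C6 (meta to the alkoxy group) and place the negative charge on C1 beside that oxygen; aryl anion 21 is then intercepted by CO2, an electrophile small enough to reach a carbanion flanked by two ortho oxygens, and acidification releases acid 22. The closest known reaction types are the three-component union of arynes, amines and CO2 to give anthranilic acids and the regioselective O-arylation of phenoxides by 3-alkoxyarynes. No ring is closed and no stereocentre is formed. The step needs regioselectivity (attack at C6 and not C1), which the C2 alkoxy group secures, and chemoselectivity (carboxylation and not protonation of 21), which is secured by complete prior deprotonation of the phenol with KH, by the silyl cap on the benzylic hydroxyl and by an aprotic ether solvent. Reversible carbonate formation between 19 and CO2 is expected only to buffer the concentration of free phenoxide, which remains the more nucleophilic species toward the aryne.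

Step 11
Reactants: 22 2-[4-methoxy-2-(3-methylbut-2-enyloxy)-6-[(triisopropylsilyloxy)methyl]phenoxy]-4-methyl-6-(3-methylbut-2-enyloxy)benzoic acid
Product: 23 methyl 2-[4-methoxy-2-(3-methylbut-2-enyloxy)-6-[(triisopropylsilyloxy)methyl]phenoxy]-4-methyl-6-(3-methylbut-2-enyloxy)benzoate
Conditions: MeI, K2CO3, DMF, 23 °C
Reagents that add atoms: iodomethane, CI
Why: SN2 O-methylation of the carboxylate, which takes place at the methyl carbon of the reagent and is therefore insensitive to the two ortho substituents that would block a carbonyl-addition esterification.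

Step 12
Reactants: 23 methyl 2-[4-methoxy-2-(3-methylbut-2-enyloxy)-6-[(triisopropylsilyloxy)methyl]phenoxy]-4-methyl-6-(3-methylbut-2-enyloxy)benzoate
Product: 24 methyl 2-[2-(hydroxymethyl)-4-methoxy-6-(3-methylbut-2-enyloxy)phenoxy]-4-methyl-6-(3-methylbut-2-enyloxy)benzoate (target)
Conditions: TBAF, AcOH, THF, 0 to 23 °C
Reagents that add atoms: none
Why: Fluoride-induced cleavage of the silicon–oxygen bond (desilylation), buffered with acetic acid so that the liberated alkoxide is protonated before it can attack the neighbouring methyl ester.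

Compound list
1 | orcinol (5-methylbenzene-1,3-diol) | Cc1cc(O)cc(O)c1 | starting material
2 | prenyl bromide (1-bromo-3-methylbut-2-ene) | CC(C)=CCBr | starting material
3 | 3-methyl-5-(3-methylbut-2-enyloxy)phenol | Cc1cc(O)cc(OCC=C(C)C)c1 | intermediate
4 | 3-methyl-5-(3-methylbut-2-enyloxy)phenyl N-isopropylcarbamate | Cc1cc(OCC=C(C)C)cc(OC(=O)NC(C)C)c1 | intermediate
5 | 3-methyl-5-(3-methylbut-2-enyloxy)phenyl N-(tert-butyldimethylsilyl)-N-isopropylcarbamate | Cc1cc(OCC=C(C)C)cc(OC(=O)N(C(C)C)[Si](C)(C)C(C)(C)C)c1 | intermediate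
6 | [2-[N-(tert-butyldimethylsilyl)-N-isopropylcarbamoyloxy]-4-methyl-6-(3-methylbut-2-enyloxy)phenyl]lithium | Cc1cc(OCC=C(C)C)c([Li])c(OC(=O)N(C(C)C)[Si](C)(C)C(C)(C)C)c1 | intermediate
7 | 5-methyl-3-(3-methylbut-2-enyloxy)-2-(trimethylsilyl)phenyl N-(tert-butyldimethylsilyl)-N-isopropylcarbamate | Cc1cc(OCC=C(C)C)c([Si](C)(C)C)c(OC(=O)N(C(C)C)[Si](C)(C)C(C)(C)C)c1 | intermediate
8 | 5-methyl-3-(3-methylbut-2-enyloxy)-2-(trimethylsilyl)phenyl N-isopropylcarbamate | Cc1cc(OCC=C(C)C)c([Si](C)(C)C)c(OC(=O)NC(C)C)c1 | intermediate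
9 | 5-methyl-3-(3-methylbut-2-enyloxy)-2-(trimethylsilyl)phenol | Cc1cc(OCC=C(C)C)c([Si](C)(C)C)c(O)c1 | intermediate
10 | 5-methyl-3-(3-methylbut-2-enyloxy)-2-(trimethylsilyl)phenyl trifluoromethanesulfonate | Cc1cc(OCC=C(C)C)c([Si](C)(C)C)c(OS(=O)(=O)C(F)(F)F)c1 | intermediate
11 | 2-hydroxy-5-methoxybenzaldehyde | COc1ccc(O)c(C=O)c1 | starting material
12 | 3-bromo-2-hydroxy-5-methoxybenzaldehyde | COc1cc(Br)c(O)c(C=O)c1 | intermediate
13 | 2,3-dihydroxy-5-methoxybenzaldehyde | COc1cc(O)c(O)c(C=O)c1 | intermediate
14 | disodium 3-formyl-5-methoxybenzene-1,2-diolate | [Na+].[Na+].COc1cc([O-])c([O-])c(C=O)c1 | intermediate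
15 | 2-hydroxy-5-methoxy-3-(3-methylbut-2-enyloxy)benzaldehyde | COc1cc(OCC=C(C)C)c(O)c(C=O)c1 | intermediate
16 | 2-(hydroxymethyl)-4-methoxy-6-(3-methylbut-2-enyloxy)phenol | COc1cc(CO)c(O)c(OCC=C(C)C)c1 | intermediate
17 | 4-methoxy-2-(3-methylbut-2-enyloxy)-6-[(triisopropylsilyloxy)methyl]phenol | Oc1c(CO[Si](C(C)C)(C(C)C)C(C)C)cc(OC)cc1OCC=C(C)C | intermediate
18 | carbon dioxide | O=C=O | starting material
19 | potassium 4-methoxy-2-(3-methylbut-2-enyloxy)-6-[(triisopropylsilyloxy)methyl]phenoxide | [K+].[O-]c1c(CO[Si](C(C)C)(C(C)C)C(C)C)cc(OC)cc1OCC=C(C)C | intermediate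
20 | 1,2-didehydro-5-methyl-3-(3-methylbut-2-enyloxy)benzene (3-prenyloxy-5-methylbenzyne) | CC1=CC#CC(OCC=C(C)C)=C1 | intermediate
21 | potassium 2-[4-methoxy-2-(3-methylbut-2-enyloxy)-6-[(triisopropylsilyloxy)methyl]phenoxy]-4-methyl-6-(3-methylbut-2-enyloxy)benzen-1-ide | [K+].Cc1cc(OCC=C(C)C)[c-]c(Oc2c(CO[Si](C(C)C)(C(C)C)C(C)C)cc(OC)cc2OCC=C(C)C)c1 | intermediate
22 | 2-[4-methoxy-2-(3-methylbut-2-enyloxy)-6-[(triisopropylsilyloxy)methyl]phenoxy]-4-methyl-6-(3-methylbut-2-enyloxy)benzoic acid | O=C(O)c1c(OCC=C(C)C)cc(C)cc1Oc1c(CO[Si](C(C)C)(C(C)C)C(C)C)cc(OC)cc1OCC=C(C)C | intermediate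
23 | methyl 2-[4-methoxy-2-(3-methylbut-2-enyloxy)-6-[(triisopropylsilyloxy)methyl]phenoxy]-4-methyl-6-(3-methylbut-2-enyloxy)benzoate | COC(=O)c1c(OCC=C(C)C)cc(C)cc1Oc1c(CO[Si](C(C)C)(C(C)C)C(C)C)cc(OC)cc1OCC=C(C)C | intermediate
24 | methyl 2-[2-(hydroxymethyl)-4-methoxy-6-(3-methylbut-2-enyloxy)phenoxy]-4-methyl-6-(3-methylbut-2-enyloxy)benzoate | COC(=O)c1c(OCC=C(C)C)cc(C)cc1Oc1c(CO)cc(OC)cc1OCC=C(C)C | target

Total step count: 12 (ring A arm steps 1–4, ring B arm steps 5–9, union and finish steps 10–12).
Longest linear sequence: 8 steps (steps 5–12, from 2-hydroxy-5-methoxybenzaldehyde 11).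

Steps most likely to fail

1. Step 10 (proposed new method). Several processes could divert the reaction:
- protonation of the aryl anion before CO2 reaches it;
- addition of the reversibly formed aryl carbonate instead of the free phenoxide, followed by acyl migration;
- an intramolecular ene reaction of the aryne with its own prenyl group;
- fluoride-induced loss of the triisopropylsilyl group, which would release a competing alkoxide.

Fallback, by known chemistry (two nucleophilic aromatic substitutions and a Pinnick oxidation), sets out from 17. Phenol 17 is heated with purchased 2,6-difluoro-4-methylbenzaldehyde (Cc1cc(F)c(C=O)c(F)c1) and K2CO3 in DMF at 80 °C, which should give 2-fluoro-6-[4-methoxy-2-(3-methylbut-2-enyloxy)-6-[(triisopropylsilyloxy)methyl]phenoxy]-4-methylbenzaldehyde F1. The remaining aldehyde-activated fluoride is displaced by prenyl alcohol and KOt-Bu in THF at 0 °C to give 2-[4-methoxy-2-(3-methylbut-2-enyloxy)-6-[(triisopropylsilyloxy)methyl]phenoxy]-4-methyl-6-(3-methylbut-2-enyloxy)benzaldehyde F2. Oxidation with NaClO2, NaH2PO4 and excess 2-methylbut-2-ene in t-BuOH/water then delivers acid 22, where the route is rejoined before step 11.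

2. Step 3. The base may instead remove an allylic O–CH2 proton of the prenyl ether, leading to Wittig rearrangement. Metalation could also occur at the ring position beside the methyl group, or the carbamate could migrate to carbon on warming.

Fallback introduces silicon before the prenyl group and sets out from 1. Orcinol with i-PrNCO and Et3N in CH2Cl2 gives 5-methyl-1,3-phenylene bis(N-isopropylcarbamate) F3. The reagent sequence of step 3 should then pass through three species in the flask:
- 5-methyl-1,3-phenylene bis[N-(tert-butyldimethylsilyl)-N-isopropylcarbamate] F4;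
- [2,6-bis[N-(tert-butyldimethylsilyl)-N-isopropylcarbamoyloxy]-4-methylphenyl]lithium F5, metalated between the two carbamate oxygens;
- 5-methyl-2-(trimethylsilyl)-1,3-phenylene bis[N-(tert-butyldimethylsilyl)-N-isopropylcarbamate] F6.

Acidic work-up gives 5-methyl-2-(trimethylsilyl)-1,3-phenylene bis(N-isopropylcarbamate) F7. Et2NH and DBU in MeCN at 40 °C cleave both carbamates to 5-methyl-2-(trimethylsilyl)benzene-1,3-diol F8. Monoalkylation with 2 and K2CO3 in acetone returns to the route at 9, here isolated, which is triflated with PhNTf2 and Et3N as in the second stage of step 4 to give 10.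

3. Step 7. Discrimination between the two phenolic oxygens may be poor, and C-prenylation or double alkylation of the electron-rich dianion, or its oxidation by traces of air, may compete.

Fallback differentiates the oxygens by tying up the first phenol before the second oxygen exists, and sets out from 12. The sequence is:
- NaBH4 in MeOH gives 2-bromo-6-(hydroxymethyl)-4-methoxyphenol F9.
- 2,2-Dimethoxypropane and PPTS in acetone close the acetonide 8-bromo-6-methoxy-2,2-dimethyl-4H-1,3-benzodioxine F10.
- Hydroxylation with KOH, Pd2(dba)3 and t-BuXPhos in 1,4-dioxane/water at 100 °C gives 6-methoxy-2,2-dimethyl-4H-1,3-benzodioxin-8-ol F11.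
- Alkylation of the only free phenol with 2 and K2CO3 in DMF gives 6-methoxy-2,2-dimethyl-8-(3-methylbut-2-enyloxy)-4H-1,3-benzodioxine F12.
- PPTS in MeOH removes the acetonide and delivers 16, where the route is rejoined before step 9.

Further compounds
F1 | step 10 | 2-fluoro-6-[4-methoxy-2-(3-methylbut-2-enyloxy)-6-[(triisopropylsilyloxy)methyl]phenoxy]-4-methylbenzaldehyde | O=Cc1c(F)cc(C)cc1Oc1c(CO[Si](C(C)C)(C(C)C)C(C)C)cc(OC)cc1OCC=C(C)C
F2 | step 10 | 2-[4-methoxy-2-(3-methylbut-2-enyloxy)-6-[(triisopropylsilyloxy)methyl]phenoxy]-4-methyl-6-(3-methylbut-2-enyloxy)benzaldehyde | O=Cc1c(OCC=C(C)C)cc(C)cc1Oc1c(CO[Si](C(C)C)(C(C)C)C(C)C)cc(OC)cc1OCC=C(C)C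
F3 | step 3 | 5-methyl-1,3-phenylene bis(N-isopropylcarbamate) | Cc1cc(OC(=O)NC(C)C)cc(OC(=O)NC(C)C)c1
F4 | step 3 | 5-methyl-1,3-phenylene bis[N-(tert-butyldimethylsilyl)-N-isopropylcarbamate] | Cc1cc(OC(=O)N(C(C)C)[Si](C)(C)C(C)(C)C)cc(OC(=O)N(C(C)C)[Si](C)(C)C(C)(C)C)c1
F5 | step 3 | [2,6-bis[N-(tert-butyldimethylsilyl)-N-isopropylcarbamoyloxy]-4-methylphenyl]lithium | Cc1cc(OC(=O)N(C(C)C)[Si](C)(C)C(C)(C)C)c([Li])c(OC(=O)N(C(C)C)[Si](C)(C)C(C)(C)C)c1
F6 | step 3 | 5-methyl-2-(trimethylsilyl)-1,3-phenylene bis[N-(tert-butyldimethylsilyl)-N-isopropylcarbamate] | Cc1cc(OC(=O)N(C(C)C)[Si](C)(C)C(C)(C)C)c([Si](C)(C)C)c(OC(=O)N(C(C)C)[Si](C)(C)C(C)(C)C)c1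
F7 | step 3 | 5-methyl-2-(trimethylsilyl)-1,3-phenylene bis(N-isopropylcarbamate) | Cc1cc(OC(=O)NC(C)C)c([Si](C)(C)C)c(OC(=O)NC(C)C)c1
F8 | step 3 | 5-methyl-2-(trimethylsilyl)benzene-1,3-diol | Cc1cc(O)c([Si](C)(C)C)c(O)c1
F9 | step 7 | 2-bromo-6-(hydroxymethyl)-4-methoxyphenol | COc1cc(Br)c(O)c(CO)c1
F10 | step 7 | 8-bromo-6-methoxy-2,2-dimethyl-4H-1,3-benzodioxine | COc1cc(Br)c2OC(C)(C)OCc2c1
F11 | step 7 | 6-methoxy-2,2-dimethyl-4H-1,3-benzodioxin-8-ol | COc1cc(O)c2OC(C)(C)OCc2c1
F12 | step 7 | 6-methoxy-2,2-dimethyl-8-(3-methylbut-2-enyloxy)-4H-1,3-benzodioxine | COc1cc(OCC=C(C)C)c2OC(C)(C)OCc2c1
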